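The earlier runs and the new flask were computed for substances that don't exist.

Two questions stand here: how much of what reacted is still target in each flask, and how that share runs along the row.

| flask | substrate | coupling partner | remark | time |
|---|---|---|---|---|
| beta | 0.0028 M | 0.12 M | run made earlier |  |
| gamma | 0.26 M | 0.12 M | run made earlier |  |
| south-west | 0.0040 M | 0.120 M |  | 4.0 d |
| north | 0.012 M | 0.120 M |  | 4.0 d |
| east | 0.040 M | 0.120 M |  | 4.0 d |
| north-east | 0.12 M | 0.120 M |  | 4.0 d |
| south | 0.40 M | 0.120 M |  | 4.0 d |

| run | time / d | target / % | side product / % |
|---|---|---|---|
| beta | 0.500 | 68.7 | 1.3 |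
| beta | 1.25 | 35.0 | 1.4 |
| beta | 2.50 | 11.5 | 1.4 |
| beta | 4.00 | 2.4 | 0.4 |
| gamma | 0.333 | 29.6 | 57.9 |
| gamma | 0.833 | 31.3 | 61.2 |
| gamma | 1.67 | 30.6 | 62.0 |
| gamma | 4.00 | 28.6 | 61.7 |

(readings scatter by 0.5 percentage points)

- share of target in all that became target or side product or over-reaction product for south-west, north, east, north-east, south, in this order
- the course of these numbers from the first flask to the last (rises all the way / falls, then rises / falls all the way / rises, then falls / hardly changes)

- in percentages every species weighs as the substrate in it: one side product counts as two
- the numbers in the tables scatter by 0.5 percentage points (one standard deviation)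
- "hardly changes" means that all values lie within two and a half points (for a concentration: within two and a half percent of the largest)

Start from beta. Its substrate is charged far below its coupling partner, 0.0028 M against 0.12 M, so you can freeze [coupling partner] there and let the target fall on one exponential (pseudo-first-order):

clock = ln(68.7% / 2.4%) / (4.00 d − 0.500 d) = 0.958 d⁻¹

Call this the clock: the first-order rate at which target is lost, as read in beta, with [coupling partner] near its full charge. Read back to the whole charge, beta's target seems born at

birth = 0.108 d

Now take south-west. Its [coupling partner] can be frozen at the fraction left once each substrate has taken one coupling partner, because 0.0040 M is far below 0.120 M: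

fraction = 96.7%

target at 4.0 d = exp(−clock × fraction × (time − birth)) = 2.72%

The weak link is 2.4%, which carries a scatter of 0.5 percentage points. So reforge the clock from the middle pair of beta readings:

clock = 0.890 d⁻¹, birth = 0.0784 d, target = 3.42%

I commit to that span for south-west. In gamma the late fall of target reads 0.0285 d⁻¹, far slower than the clock, so the share should climb as the charge grows. But gamma's side product stands at 61.7% against 28.6% of target, so the climb should end.

The forecast gives 3.2%, 4.4%, 11%, 29%, 24.5%: "The share therefore rises, then falls."

The flasks give 3.10%, 4.37%, 10.9%, 29.6%, 22.4%, and the shape rises, then falls.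

    2 substrate → side product (k = 1.40 M⁻¹ h⁻¹)
    coupling partner + target → over-reaction product (k = 0.330 M⁻¹ h⁻¹)
    substrate + coupling partner → target (k = 2.50 M⁻¹ h⁻¹)

In south-west the target's half-life by over-reaction alone, with coupling partner as charged, is 0.73 d, short against the 4.0 d of the run. Run the first clock, 0.958 d⁻¹, at that flask's 93.6% of coupling partner over the second stretch, and 18.4% of target becomes 3.07%, where 3.10% stands. In north-east, coupling partner falls from 16.6% to 8.70%; the same clock at the mean of these turns 36.9% of target into 28.9%, and the flask holds 29.6%.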